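Birch, with 15 mol% of free catalyst, reaches 47.2% of product at 12.0 h; oak, with 6.7 mol%, reaches 53.6% at 30.0 h. Loading times time, c·t, is nearly equal in the two, 1.80 h and 2.01 h, so product follows the turns each catalyst has had time for.

| setting | oak | birch | flask |
|---|---|---|---|
| substrate | 0.30 M | 0.30 M | 0.30 M |
| gas | 11 mM (held) | 11 mM (held) | 11 mM (held) |
| free catalyst | 6.7 mol% | 15 mol% | 10 mol% |
| remark | run made earlier | run made earlier |  |
| time |  |  | 2.0 d |

| run | time / h | product / % |
|---|---|---|
| oak | 4.00 | 7.7 |
| oak | 12.0 | 24.0 |
| oak | 20.0 | 38.6 |
| oak | 30.0 | 53.6 |
| oak | 50.0 | 75.0 |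
| birch | 4.00 | 16.7 |
| birch | 12.0 | 47.2 |
| birch | 20.0 | 68.8 |
| birch | 30.0 | 84.4 |
| birch | 50.0 | 97.3 |

(standard deviation of a reading: 0.5 percentage points)

- product at 2.0 d, in percent of the substrate charged
- concentration of coupling partner in solution at 12 h, in percent of saturation
- the change that raises the amount of product at 2.0 d, in percent of the substrate charged most ("none" if none brings more than 2 percentage points) (Thursday's / Tuesday's / Sunday's / none)
- amount of product at 2.0 d, in percent of the substrate charged, after Tuesday's

- Thursday's: doubling the transfer coefficient of the gas, all else as stated
- Tuesday's: doubling the amount of free catalyst, all else as stated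
- Sunday's: doubling the saturation concentration of gas, all else as stated

- percent here means substrate units held: one idle complex counts as two
- at the start none of coupling partner is dissolved
- the earlier runs were read with a standard deviation of 0.5 percentage points
- on the list of suspects stand: coupling partner + free catalyst -> catalyst intermediate A; catalyst intermediate A -> by-product + catalyst intermediate B; substrate + catalyst intermediate B -> catalyst intermediate C; catalyst intermediate C -> free catalyst + product; gas <-> coupling partner; substrate + catalyst intermediate C <-> idle complex; coupling partner -> decomposed reagent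

A turn costs two times. The substrate time a is the cost of the step substrate + catalyst intermediate B at full charge, stretching to a/s when a fraction s of the substrate remains; b is the rest of the round, which s leaves alone. Summing turns gives c·t = −a·ln s + b·x, with x the fraction converted. Two birch readings give a = 1.79 h and b = 1.39 h.

The flask has c·t = 4.80 h, which birch reaches at 32.0 h, so birch's nearest reading, 84.4% at 30.0 h, serves as first x. Put back, it leaves s = 13.2%; once more, 13.4%. At that s in the flask a/s stands at 9.61 times b, so by then the substrate step is the rate-limiting step. Tuesday's doubles c·t and leaves about 1.02%, while the gas changes touch b, the smaller time.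

The forecast says 86.5%, 75% of saturation, Tuesday's, and 98.8% after it, adding: “The dissolved level can't be pinned down”.

The flask gives 87.1%, 99.4% of saturation, Tuesday's, and 98.8% after it.

    coupling partner + free catalyst → catalyst intermediate A (k = 0.0590 L mol⁻¹ s⁻¹)
    catalyst intermediate A → by-product + catalyst intermediate B (k = 6.50 × 10⁻⁴ s⁻¹)
    substrate + catalyst intermediate B → catalyst intermediate C (k = 4.80 × 10⁻⁴ L mol⁻¹ s⁻¹)
    catalyst intermediate C → free catalyst + product (k = 0.0410 s⁻¹)
    gas ⇌ coupling partner, rate k5*(csat - [coupling partner]) (kL = 0.0320 s⁻¹)
    substrate + catalyst intermediate C ⇌ idle complex, settled at all times (K = 11.0 L mol⁻¹)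
    coupling partner → decomposed reagent (k = 2.80 × 10⁻⁶ s⁻¹)

In the flask left until 12 h, gas refills coupling partner with a half-life of 21.7 s, far shorter than the 0.959 h that coupling partner has against free catalyst, then 11.3% of the catalyst charged. The flask holds 99.4% of saturation at 12 h, against the forecast's 75%. Substrate left in the flask stands at 13%, against 13.4% from a and b. With 17 mol% of free catalyst, a and b leave 2.26%, and that neighbour flask holds 2.45%.

Readings and results come from a simulation from invented constants; noise was put on by code.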